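**Retrosynthetic overview**
- The target is reached from a ring B phenol (free OH on C6, ring A aryloxy group already on C1) by O-prenylation and removal of two silyl ethers.
- The strategy rests on ring B: C4 (OMe) and C6 (O-prenyl) are meta with unsubstituted C5 between them, a resorcinol monoether pattern. Ring B is therefore cut at C5–C6, C3–C4 and C1–C6 into methoxyacetylene (C4, C5) and a 4-aryloxy-3-(silyloxymethyl)cyclobutenone (C6, C1, C2, C3).
- The cyclobutenone comes from (2+2) addition of an aryloxyketene to ethoxyacetylene, then addition of a hydroxymethyl anion equivalent, acid-induced carbonyl transposition and silylation.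
- The ketene precursor is the O-carboxymethyl ether of monosilylated methyl 2,6-dihydroxy-4-methylbenzoate.
- Ring order: ring A is bought, the four-membered ring is built on its ether oxygen, and ring B is formed last from that ring.

Key step: step 10

Remark: the ring A phenol is carried as a triisopropylsilyl ether (more robust to carbonate and to the organolithium than a tert-butyldimethylsilyl ether), methoxyacetylene is taken as not purchasable and is made in step 9, and all intermediates with a stereocentre are racemic (the target has none).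

**Step 1**
Reactants: 1 methyl 2,6-dihydroxy-4-methylbenzoate
Product: 2 methyl 2-hydroxy-4-methyl-6-[(triisopropylsilyl)oxy]benzoate
Conditions: TIPSCl (1.05 equiv), imidazole, DMF, 0 °C to rt
Reagents that add atoms: triisopropylsilyl chloride (TIPSCl), CC(C)[Si](Cl)(C(C)C)C(C)C
Why: Silylation of a phenol with a silyl chloride and imidazole: the two hydroxyls of 1 are equivalent, and once one is silylated the other is held in a hydrogen bond to the ester carbonyl beside a bulky neighbour, so one equivalent of reagent should stop at the mono-ether.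

**Step 2**
Reactants: 2 methyl 2-hydroxy-4-methyl-6-[(triisopropylsilyl)oxy]benzoate; 3 benzyl bromoacetate
Product: 4 methyl 2-[2-(benzyloxy)-2-oxoethoxy]-4-methyl-6-[(triisopropylsilyl)oxy]benzoate
Conditions: K2CO3, acetone, 50 °C
Reagents that add atoms: none
Why: Williamson ether synthesis: the remaining phenol, although chelated, is alkylated by the reactive α-bromo ester with carbonate in an aprotic solvent, conditions mild enough to leave the aryl silyl ether intact and to avoid Dieckmann-type closure onto the ring ester.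

**Step 3**
Reactants: 4 methyl 2-[2-(benzyloxy)-2-oxoethoxy]-4-methyl-6-[(triisopropylsilyl)oxy]benzoate
Product: 5 2-{2-(methoxycarbonyl)-5-methyl-3-[(triisopropylsilyl)oxy]phenoxy}acetic acid
Conditions: H2 (1 atm), Pd/C, EtOAc, rt
Reagents that add atoms: none
Why: Hydrogenolysis of a benzyl ester over palladium is neutral and leaves the aryl silyl ether, the methyl ester and the aryl–O–CH2 bond (not benzylic) untouched.

**Step 4**
Reactants: 5 2-{2-(methoxycarbonyl)-5-methyl-3-[(triisopropylsilyl)oxy]phenoxy}acetic acid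
Product: 6 methyl 2-(2-chloro-2-oxoethoxy)-4-methyl-6-[(triisopropylsilyl)oxy]benzoate
Conditions: (COCl)2, DMF (cat.), CH2Cl2, 0 °C to rt; volatiles removed, used crude
Reagents that add atoms: oxalyl chloride, O=C(Cl)C(Cl)=O
Why: Standard conversion of a carboxylic acid into its chloride with oxalyl chloride and catalytic DMF (Vilsmeier-type activation); the hindered methyl ester and the silyl ether should tolerate the anhydrous HCl formed.

**Step 5**
Reactants: 6 methyl 2-(2-chloro-2-oxoethoxy)-4-methyl-6-[(triisopropylsilyl)oxy]benzoate; 7 ethoxyacetylene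
Product: 9 methyl 2-[(2-ethoxy-4-oxocyclobut-2-en-1-yl)oxy]-4-methyl-6-[(triisopropylsilyl)oxy]benzoate (racemic), via aryloxyketene 8 (not isolated)
Conditions: ethoxyacetylene (3 equiv), Et3N (slow addition), CH2Cl2, 0 °C to rt
Reagents that add atoms: none
Why: Dehydrochlorination of the acid chloride by the amine gives the aryloxyketene, which undergoes the known (2+2) cycloaddition of ketenes with alkoxyacetylenes, the nucleophilic unsubstituted alkyne carbon bonding to the ketene carbonyl carbon so that ethoxy ends on C3 and the aryloxy carbon becomes C4; the C4 stereocentre forms as a racemate.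

**Step 6**
Reactants: 10 (tributylstannyl)methanol
Product: 11 tributyl[(1-ethoxyethoxy)methyl]stannane (racemic acetal)
Conditions: ethyl vinyl ether, PPTS (cat.), CH2Cl2, rt
Reagents that add atoms: ethyl vinyl ether, C=COCC
Why: Acid-catalysed addition of the alcohol to the vinyl ether (acetalization) gives the 1-ethoxyethyl-protected hydroxymethylstannane, a known precursor of a hydroxymethyl anion equivalent; the acetal carbon is racemic and is removed in step 7.

**Step 7**
Reactants: 9 methyl 2-[(2-ethoxy-4-oxocyclobut-2-en-1-yl)oxy]-4-methyl-6-[(triisopropylsilyl)oxy]benzoate; 11 tributyl[(1-ethoxyethoxy)methyl]stannane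
Product: 14 methyl 2-{[2-(hydroxymethyl)-4-oxocyclobut-2-en-1-yl]oxy}-4-methyl-6-[(triisopropylsilyl)oxy]benzoate (racemic), via alkoxymethyllithium 12 (not isolated), via lithium alkoxide adduct 13 (not isolated)
Conditions: 11, n-BuLi, THF, −78 °C; add 9, −78 °C; then 1 M HCl, THF, 0 °C to rt
Reagents that add atoms: water, O
Why: Tin–lithium exchange gives the α-alkoxymethyllithium, which adds to the carbonyl of the vinylogous ester, and aqueous acid then ionizes the tertiary allylic alkoxide, lets water attack the ethoxy-bearing carbon (1,3-carbonyl transposition, the standard route from 3-alkoxycyclobutenones to 3-substituted cyclobutenones) and hydrolyses the acetal; addition–elimination at the ethoxy-bearing carbon would lead to the same constitution, and the aryloxy-bearing stereocentre stays racemic.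

**Step 8**
Reactants: 14 methyl 2-{[2-(hydroxymethyl)-4-oxocyclobut-2-en-1-yl]oxy}-4-methyl-6-[(triisopropylsilyl)oxy]benzoate
Product: 15 methyl 2-{[2-({[tert-butyl(dimethyl)silyl]oxy}methyl)-4-oxocyclobut-2-en-1-yl]oxy}-4-methyl-6-[(triisopropylsilyl)oxy]benzoate (racemic)
Conditions: TBSOTf, 2,6-lutidine, CH2Cl2, −78 °C
Reagents that add atoms: tert-butyldimethylsilyl triflate (TBSOTf), CC(C)(C)[Si](C)(C)OS(=O)(=O)C(F)(F)F
Why: Silylation of the primary alcohol with a silyl triflate and a hindered, non-nucleophilic base at low temperature spares the electrophilic enone; the silyl ether is needed because a free hydroxyl would capture the ketene of step 10 as a butenolide.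

**Step 9**
Reactants: 16 2-chloro-1,1-dimethoxyethane (chloroacetaldehyde dimethyl acetal)
Product: 18 methoxyacetylene, via sodium methoxyacetylide 17 (not isolated)
Conditions: NaNH2 (3 equiv), liquid NH3, −33 °C; NH3 evaporated; cold saturated aqueous NaCl, −70 °C to rt; distilled into cold toluene and used at once
Reagents that add atoms: none
Why: Twofold base-induced elimination (HCl, then methanol) from the chloroacetal with NaNH2 gives the sodium acetylide of the ynol ether, the established preparation of alkoxyacetylenes, and protonation on aqueous quench releases the volatile alkyne.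

**Step 10**
Reactants: 15 methyl 2-{[2-({[tert-butyl(dimethyl)silyl]oxy}methyl)-4-oxocyclobut-2-en-1-yl]oxy}-4-methyl-6-[(triisopropylsilyl)oxy]benzoate; 18 methoxyacetylene
Product: 23 methyl 2-[2-({[tert-butyl(dimethyl)silyl]oxy}methyl)-6-hydroxy-4-methoxyphenoxy]-4-methyl-6-[(triisopropylsilyl)oxy]benzoate, via vinylketene 19 (not isolated), via vinylcyclobutenone 20 (not isolated), via dienylketene 21 (not isolated), via cyclohexadienone 22 (not isolated)
Conditions: methoxyacetylene (3 equiv), toluene, 80 °C, sealed tube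
Reagents that add atoms: none
Why: On heating, the four-membered ring of 15 undergoes conrotatory 4-electron cleavage of its C1–C4 bond to an aryloxy-substituted vinylketene (a donor on C4 eases this opening), and methoxyacetylene adds across the ketene C=C in a (2+2) cycloaddition that makes the C5–C6 and C3–C4 bonds of ring B. The 4-alkenyl-3-methoxycyclobutenone so formed reopens to a dienylketene, ring B closes by disrotatory 6-electron electrocyclization (C1–C6 bond), and the cyclohexa-2,4-dienone tautomerizes to the phenol. This is the Danheiser benzannulation of a cyclobutenone with an alkoxyacetylene, used here on a substrate whose C4 substituent is an aryl ether, so the hindered diaryl ether carbon starts as an sp3 carbon and never has to be made by a coupling. No stereocentre survives: the C4 centre of 15 and the sp3 carbons of 20 and 22 all become aromatic carbons, and the geometry of the enol ether double bond has no consequence. The step needs regioselectivity in the (2+2) addition, which the polarization of the ynol ether secures (its nucleophilic unsubstituted carbon bonds to the electrophilic ketene carbonyl carbon, placing OMe meta to the new phenol and para to the aryloxy carbon), and it needs the ketene to escape internal capture, which the silyl ether on the hydroxymethyl group secures.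

**Step 11**
Reactants: 23 methyl 2-[2-({[tert-butyl(dimethyl)silyl]oxy}methyl)-6-hydroxy-4-methoxyphenoxy]-4-methyl-6-[(triisopropylsilyl)oxy]benzoate; 24 prenyl bromide (1-bromo-3-methylbut-2-ene)
Product: 25 methyl 2-{2-({[tert-butyl(dimethyl)silyl]oxy}methyl)-4-methoxy-6-[(3-methylbut-2-en-1-yl)oxy]phenoxy}-4-methyl-6-[(triisopropylsilyl)oxy]benzoate
Conditions: prenyl bromide, K2CO3, acetone, rt to 40 °C
Reagents that add atoms: none
Why: Williamson ether synthesis at the only free phenol; the primary allylic bromide reacts by SN2 at oxygen under mild carbonate conditions that both silyl ethers should tolerate.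

**Step 12**
Reactants: 25 methyl 2-{2-({[tert-butyl(dimethyl)silyl]oxy}methyl)-4-methoxy-6-[(3-methylbut-2-en-1-yl)oxy]phenoxy}-4-methyl-6-[(triisopropylsilyl)oxy]benzoate
Product: 26 methyl 2-hydroxy-6-{2-(hydroxymethyl)-4-methoxy-6-[(3-methylbut-2-en-1-yl)oxy]phenoxy}-4-methylbenzoate (CNP0532721.0)
Conditions: TBAF (2.5 equiv), AcOH (2.5 equiv), THF, 0 °C to rt
Reagents that add atoms: none
Why: Fluoride-induced cleavage of both silicon–oxygen bonds (alkyl tert-butyldimethylsilyl and aryl triisopropylsilyl ethers), buffered with acetic acid so that the methyl ester and the prenyl ether are untouched.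

**Compound list**
1 | methyl 2,6-dihydroxy-4-methylbenzoate | COC(=O)c1c(O)cc(C)cc1O | starting material
2 | methyl 2-hydroxy-4-methyl-6-[(triisopropylsilyl)oxy]benzoate | COC(=O)c1c(O)cc(C)cc1O[Si](C(C)C)(C(C)C)C(C)C | intermediate
3 | benzyl bromoacetate | BrCC(=O)OCc1ccccc1 | starting material
4 | methyl 2-[2-(benzyloxy)-2-oxoethoxy]-4-methyl-6-[(triisopropylsilyl)oxy]benzoate | COC(=O)c1c(OCC(=O)OCc2ccccc2)cc(C)cc1O[Si](C(C)C)(C(C)C)C(C)C | intermediate
5 | 2-{2-(methoxycarbonyl)-5-methyl-3-[(triisopropylsilyl)oxy]phenoxy}acetic acid | COC(=O)c1c(OCC(=O)O)cc(C)cc1O[Si](C(C)C)(C(C)C)C(C)C | intermediate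
6 | methyl 2-(2-chloro-2-oxoethoxy)-4-methyl-6-[(triisopropylsilyl)oxy]benzoate | COC(=O)c1c(OCC(Cl)=O)cc(C)cc1O[Si](C(C)C)(C(C)C)C(C)C | intermediate
7 | ethoxyacetylene | CCOC#C | starting material
8 | aryloxyketene: methyl 4-methyl-2-[(2-oxoethenyl)oxy]-6-[(triisopropylsilyl)oxy]benzoate | COC(=O)c1c(OC=C=O)cc(C)cc1O[Si](C(C)C)(C(C)C)C(C)C | intermediate
9 | methyl 2-[(2-ethoxy-4-oxocyclobut-2-en-1-yl)oxy]-4-methyl-6-[(triisopropylsilyl)oxy]benzoate (racemic) | CCOC1=CC(=O)C1Oc1cc(C)cc(O[Si](C(C)C)(C(C)C)C(C)C)c1C(=O)OC | intermediate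
10 | (tributylstannyl)methanol | CCCC[Sn](CCCC)(CCCC)CO | starting material
11 | tributyl[(1-ethoxyethoxy)methyl]stannane (racemic) | CCCC[Sn](CCCC)(CCCC)COC(C)OCC | intermediate
12 | [(1-ethoxyethoxy)methyl]lithium | [Li]COC(C)OCC | intermediate
13 | lithium alkoxide of methyl 2-({2-ethoxy-4-[(1-ethoxyethoxy)methyl]-4-hydroxycyclobut-2-en-1-yl}oxy)-4-methyl-6-[(triisopropylsilyl)oxy]benzoate (mixture of racemic diastereomers) | CCOC1=CC(O[Li])(COC(C)OCC)C1Oc1cc(C)cc(O[Si](C(C)C)(C(C)C)C(C)C)c1C(=O)OC | intermediate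
14 | methyl 2-{[2-(hydroxymethyl)-4-oxocyclobut-2-en-1-yl]oxy}-4-methyl-6-[(triisopropylsilyl)oxy]benzoate (racemic) | O=C1C=C(CO)C1Oc1cc(C)cc(O[Si](C(C)C)(C(C)C)C(C)C)c1C(=O)OC | intermediate
15 | methyl 2-{[2-({[tert-butyl(dimethyl)silyl]oxy}methyl)-4-oxocyclobut-2-en-1-yl]oxy}-4-methyl-6-[(triisopropylsilyl)oxy]benzoate (racemic; key-step precursor) | O=C1C=C(CO[Si](C)(C)C(C)(C)C)C1Oc1cc(C)cc(O[Si](C(C)C)(C(C)C)C(C)C)c1C(=O)OC | intermediate
16 | 2-chloro-1,1-dimethoxyethane | COC(CCl)OC | starting material
17 | sodium methoxyacetylide (NaC≡COMe) | COC#C[Na] | intermediate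
18 | methoxyacetylene | COC#C | intermediate
19 | vinylketene: methyl 2-{[2-({[tert-butyl(dimethyl)silyl]oxy}methyl)-4-oxobuta-1,3-dien-1-yl]oxy}-4-methyl-6-[(triisopropylsilyl)oxy]benzoate (alkene geometry not defined) | O=C=CC(CO[Si](C)(C)C(C)(C)C)=COc1cc(C)cc(O[Si](C(C)C)(C(C)C)C(C)C)c1C(=O)OC | intermediate
20 | vinylcyclobutenone: methyl 2-{[2-({[tert-butyl(dimethyl)silyl]oxy}methyl)-2-(2-methoxy-4-oxocyclobut-2-en-1-yl)ethenyl]oxy}-4-methyl-6-[(triisopropylsilyl)oxy]benzoate (racemic) | COC1=CC(=O)C1C(CO[Si](C)(C)C(C)(C)C)=COc1cc(C)cc(O[Si](C(C)C)(C(C)C)C(C)C)c1C(=O)OC | intermediate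
21 | dienylketene: methyl 2-{[2-({[tert-butyl(dimethyl)silyl]oxy}methyl)-4-methoxy-6-oxohexa-1,3,5-trien-1-yl]oxy}-4-methyl-6-[(triisopropylsilyl)oxy]benzoate | O=C=CC(OC)=CC(CO[Si](C)(C)C(C)(C)C)=COc1cc(C)cc(O[Si](C(C)C)(C(C)C)C(C)C)c1C(=O)OC | intermediate
22 | cyclohexadienone: methyl 2-{[2-({[tert-butyl(dimethyl)silyl]oxy}methyl)-4-methoxy-6-oxocyclohexa-2,4-dien-1-yl]oxy}-4-methyl-6-[(triisopropylsilyl)oxy]benzoate (racemic) | O=C1C=C(OC)C=C(CO[Si](C)(C)C(C)(C)C)C1Oc1cc(C)cc(O[Si](C(C)C)(C(C)C)C(C)C)c1C(=O)OC | intermediate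
23 | methyl 2-[2-({[tert-butyl(dimethyl)silyl]oxy}methyl)-6-hydroxy-4-methoxyphenoxy]-4-methyl-6-[(triisopropylsilyl)oxy]benzoate (key-step product) | COc1cc(O)c(Oc2cc(C)cc(O[Si](C(C)C)(C(C)C)C(C)C)c2C(=O)OC)c(CO[Si](C)(C)C(C)(C)C)c1 | intermediate
24 | prenyl bromide (1-bromo-3-methylbut-2-ene) | CC(C)=CCBr | starting material
25 | methyl 2-{2-({[tert-butyl(dimethyl)silyl]oxy}methyl)-4-methoxy-6-[(3-methylbut-2-en-1-yl)oxy]phenoxy}-4-methyl-6-[(triisopropylsilyl)oxy]benzoate | COc1cc(OCC=C(C)C)c(Oc2cc(C)cc(O[Si](C(C)C)(C(C)C)C(C)C)c2C(=O)OC)c(CO[Si](C)(C)C(C)(C)C)c1 | intermediate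
26 | methyl 2-hydroxy-6-{2-(hydroxymethyl)-4-methoxy-6-[(3-methylbut-2-en-1-yl)oxy]phenoxy}-4-methylbenzoate | COC(=O)c1c(O)cc(C)cc1Oc1c(CO)cc(OC)cc1OCC=C(C)C | target

**Step count**
Total: 12 steps. Longest linear sequence: 10 steps (1 to 26 through steps 1–5, 7, 8, 10, 11, 12); steps 6 and 9 prepare the two reagents.

**Steps most likely to fail**

Step 10. Capture of the vinylketene by methoxyacetylene may lose out to acylation of the newly formed phenol by the ketene, to ketene dimerization, or to escape of the volatile alkyne; a cyclobutenone with an aryl ether on C4 is also a little-used substrate for this benzannulation. The fallback gives up the de novo construction of ring B and makes the diaryl ether bond by cross-coupling; it sets out from phenol 2 and comes back to the route at phenol 23.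
- Ring B partner: commercial 2-(benzyloxy)-4-methoxybenzaldehyde would be oxidized (mCPBA, CH2Cl2, Baeyer–Villiger) to 2-(benzyloxy)-4-methoxyphenyl formate F1, which is methanolysed (K2CO3, MeOH) to 2-(benzyloxy)-4-methoxyphenol F2.
- Ortho-formylation at its only free ortho position (MgCl2, Et3N, paraformaldehyde, MeCN, reflux) would give 3-(benzyloxy)-2-hydroxy-5-methoxybenzaldehyde F3.
- NaBH4 reduction would give 2-(benzyloxy)-6-(hydroxymethyl)-4-methoxyphenol F4, and silylation of the primary alcohol (TBSCl, imidazole, 0 °C) would give 2-(benzyloxy)-6-({[tert-butyl(dimethyl)silyl]oxy}methyl)-4-methoxyphenol F5.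
- Ring A partner: phenol 2 would be converted (Tf2O, pyridine, CH2Cl2) into methyl 4-methyl-2-[(triisopropylsilyl)oxy]-6-{[(trifluoromethyl)sulfonyl]oxy}benzoate F6.
- Palladium-catalysed diaryl ether coupling of F5 with F6 (Pd(OAc)2, tBuXPhos, K3PO4, toluene, 100 °C) would give methyl 2-[2-(benzyloxy)-6-({[tert-butyl(dimethyl)silyl]oxy}methyl)-4-methoxyphenoxy]-4-methyl-6-[(triisopropylsilyl)oxy]benzoate F7.
- Hydrogenolysis of the benzyl ether (H2, Pd/C, EtOAc) gives 23, which continues with steps 11 and 12.

Step 5. Oligomerization of the aryloxyketene and acylation of the amine or of the alkyne by the acid chloride may outrun the cycloaddition. The fallback builds the cyclobutenone with the hydroxymethyl carbon already in the alkyne partner, by a keteniminium (2+2) cycloaddition; it sets out from acid chloride 6, bypasses steps 5, 7 and 8, and comes back at cyclobutenone 15.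
- Acid chloride 6 with dimethylamine (THF, 0 °C) would give methyl 2-[2-(dimethylamino)-2-oxoethoxy]-4-methyl-6-[(triisopropylsilyl)oxy]benzoate F8.
- Activation with Tf2O and 2,4,6-collidine in 1,2-dichloroethane in the presence of an excess of commercial tert-butyldimethyl(prop-2-yn-1-yloxy)silane would give the keteniminium salt N-(2-{2-(methoxycarbonyl)-5-methyl-3-[(triisopropylsilyl)oxy]phenoxy}ethenylidene)-N-methylmethanaminium triflate F9.
- F9 adds to the terminal alkyne with its unsubstituted carbon at the iminium carbon, giving the cyclobutenyliminium triflate N-[2-{2-(methoxycarbonyl)-5-methyl-3-[(triisopropylsilyl)oxy]phenoxy}-3-({[tert-butyl(dimethyl)silyl]oxy}methyl)cyclobut-3-en-1-ylidene]-N-methylmethanaminium triflate F10.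
- Hydrolysis with aqueous NaHCO3 gives 15. The excess of alkyne is meant to suppress cyclization of the keteniminium ion onto ring A.

Step 7. Hydrolysis of the acetal needs longer contact with aqueous acid than the transposition does, and during this time the strained hydroxymethyl enone may decompose or the aryl silyl ether may be lost. The fallback separates the two events by using an ether that is removed oxidatively; it sets out from 9 (reagent made from 10) and comes back at alcohol 14.
- (Tributylstannyl)methanol 10 would be alkylated (NaH, 4-methoxybenzyl chloride, THF/DMF) to tributyl{[(4-methoxybenzyl)oxy]methyl}stannane F11.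
- Tin–lithium exchange (n-BuLi, THF, −78 °C) would give {[(4-methoxybenzyl)oxy]methyl}lithium F12.
- Addition to 9 would give the lithium alkoxide of methyl 2-[(2-ethoxy-4-hydroxy-4-{[(4-methoxybenzyl)oxy]methyl}cyclobut-2-en-1-yl)oxy]-4-methyl-6-[(triisopropylsilyl)oxy]benzoate F13.
- A brief quench with dilute HCl at 0 °C would give methyl 2-{[2-{[(4-methoxybenzyl)oxy]methyl}-4-oxocyclobut-2-en-1-yl]oxy}-4-methyl-6-[(triisopropylsilyl)oxy]benzoate F14.
- DDQ in CH2Cl2/pH 7 buffer at 0 °C removes the 4-methoxybenzyl group and gives 14.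

**Further compounds**
F1 | step 10 | 2-(benzyloxy)-4-methoxyphenyl formate | O=COc1ccc(OC)cc1OCc1ccccc1
F2 | step 10 | 2-(benzyloxy)-4-methoxyphenol | Oc1ccc(OC)cc1OCc1ccccc1
F3 | step 10 | 3-(benzyloxy)-2-hydroxy-5-methoxybenzaldehyde | O=Cc1cc(OC)cc(OCc2ccccc2)c1O
F4 | step 10 | 2-(benzyloxy)-6-(hydroxymethyl)-4-methoxyphenol | OCc1cc(OC)cc(OCc2ccccc2)c1O
F5 | step 10 | 2-(benzyloxy)-6-({[tert-butyl(dimethyl)silyl]oxy}methyl)-4-methoxyphenol | CC(C)(C)[Si](C)(C)OCc1cc(OC)cc(OCc2ccccc2)c1O
F6 | step 10 | methyl 4-methyl-2-[(triisopropylsilyl)oxy]-6-{[(trifluoromethyl)sulfonyl]oxy}benzoate | COC(=O)c1c(OS(=O)(=O)C(F)(F)F)cc(C)cc1O[Si](C(C)C)(C(C)C)C(C)C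
F7 | step 10 | methyl 2-[2-(benzyloxy)-6-({[tert-butyl(dimethyl)silyl]oxy}methyl)-4-methoxyphenoxy]-4-methyl-6-[(triisopropylsilyl)oxy]benzoate | COc1cc(OCc2ccccc2)c(Oc2cc(C)cc(O[Si](C(C)C)(C(C)C)C(C)C)c2C(=O)OC)c(CO[Si](C)(C)C(C)(C)C)c1
F8 | step 5 | methyl 2-[2-(dimethylamino)-2-oxoethoxy]-4-methyl-6-[(triisopropylsilyl)oxy]benzoate | COC(=O)c1c(OCC(=O)N(C)C)cc(C)cc1O[Si](C(C)C)(C(C)C)C(C)C
F9 | step 5 | N-(2-{2-(methoxycarbonyl)-5-methyl-3-[(triisopropylsilyl)oxy]phenoxy}ethenylidene)-N-methylmethanaminium triflate | COC(=O)c1c(OC=C=[N+](C)C)cc(C)cc1O[Si](C(C)C)(C(C)C)C(C)C.[O-]S(=O)(=O)C(F)(F)F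
F10 | step 5 | N-[2-{2-(methoxycarbonyl)-5-methyl-3-[(triisopropylsilyl)oxy]phenoxy}-3-({[tert-butyl(dimethyl)silyl]oxy}methyl)cyclobut-3-en-1-ylidene]-N-methylmethanaminium triflate (racemic) | C[N+](C)=C1C=C(CO[Si](C)(C)C(C)(C)C)C1Oc1cc(C)cc(O[Si](C(C)C)(C(C)C)C(C)C)c1C(=O)OC.[O-]S(=O)(=O)C(F)(F)F
F11 | step 7 | tributyl{[(4-methoxybenzyl)oxy]methyl}stannane | CCCC[Sn](CCCC)(CCCC)COCc1ccc(OC)cc1
F12 | step 7 | {[(4-methoxybenzyl)oxy]methyl}lithium | [Li]COCc1ccc(OC)cc1
F13 | step 7 | lithium alkoxide of methyl 2-[(2-ethoxy-4-hydroxy-4-{[(4-methoxybenzyl)oxy]methyl}cyclobut-2-en-1-yl)oxy]-4-methyl-6-[(triisopropylsilyl)oxy]benzoate (racemic diastereomers) | CCOC1=CC(O[Li])(COCc2ccc(OC)cc2)C1Oc1cc(C)cc(O[Si](C(C)C)(C(C)C)C(C)C)c1C(=O)OC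
F14 | step 7 | methyl 2-{[2-{[(4-methoxybenzyl)oxy]methyl}-4-oxocyclobut-2-en-1-yl]oxy}-4-methyl-6-[(triisopropylsilyl)oxy]benzoate (racemic) | O=C1C=C(COCc2ccc(OC)cc2)C1Oc1cc(C)cc(O[Si](C(C)C)(C(C)C)C(C)C)c1C(=O)OC
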